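## Analysis of the target

The target (37) is a cembranoid: a 14-membered carbocycle (C1–C14) with a δ-lactone bridging C1 and C3 (ring atoms O–C16(=O)–C15–C1–C2–C3, methyl C17 on C15). It also carries a trans trisubstituted epoxide at C11–C12 (methyl C20), a tertiary carbinol at C4 (methyl C18), an allylic secondary alcohol at C7 and an exocyclic methylene C19 on C8. Its seven stereocentres are (1R,3R,4S,7S,11S,12S,15S). In the lactone the C1 and C3 ring bonds are cis and the C15 methyl is trans to the C1 branch, so all three substituents can be equatorial and C15 should be the thermodynamically preferred epimer. C3 and C4 are erythro, the epoxide maps onto an E olefin, and C7 is 1,4-remote from C4 and needs reagent control. The sensitive groups are the acid-labile epoxide, the enolisable and nucleophile-sensitive lactone, and the allylic alcohol next to the 1,1-disubstituted alkene. The synthesis is hard because a 14-membered ring must be closed without touching these groups, three separate stereochemical clusters (C1/C15, C3/C4, C7) cannot relay information to each other, and several alkenes must be told apart. The strategy rests on the C9–C10 bond. C9 is allylic to C8=C19 and C10 is allylic to C11=C12, and C9–C8(=C19) is a 2-substituted allyl with two equivalent CH2 termini. An allyl-metal electrophile at C9 and a stabilised allylic carbanion at C10 can therefore be joined with no regiochemical or stereochemical question at the new bond.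

## Retrosynthetic reasoning

**37 ⇐ 36 ⇐ 35 (O–Si bond; the two C–O bonds of the epoxide).** The epoxide is the most fragile group, so it is introduced last but one and only the C7 silyl ether is removed after it. A trans epoxide at C11–C12 corresponds to the E-trisubstituted olefin of 35. This olefin is far more nucleophilic than the 1,1-disubstituted C8=C19 bond, so a reagent-controlled oxygen transfer has to achieve site and face selectivity only.

**35 ⇐ 34 (C10–S bond).** The C10 sulfonyl group of 34 exists only to make C10 nucleophilic. Its reductive removal must leave the C11=C12 double bond in place and E.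

**34 ⇐ 33 (C9–C10 bond, ring closure).** Cutting here places the ring closure between two allylic carbons and away from every stereocentre. It gives the seco compound 33 with an allylic sulfone at C10 and an allylic carbonate at C9. The forward step has to form a 14-membered ring by C-alkylation at the sulfone α-carbon; the electrophile needs no regiocontrol because its two termini are equivalent.

**33 ⇐ 32 ⇐ 31 ⇐ 30 ⇐ 29 ⇐ 28 ⇐ 25 + 27 (C7–C8 bond).** The carbonate of 33 comes from the primary allylic alcohol of 32. The C8/C9/C19 unit is joined to C7 by adding the alkenyl bromide 27 (from 26) to the aldehyde 25 in a chromium-mediated coupling that tolerates the lactone and the sulfone. C7 has no neighbour that could control it, so the epimeric adduct 28 is oxidised to the enone 29 and reduced under catalyst control to 30. The two triethylsilyl groups of 31 (on O9 and O4) are removed together, so the C7 tert-butyldimethylsilyl ether is the only protecting group left in 33.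

**25 ⇐ 24 ⇐ 22 ⇐ 21 ⇐ 19 ⇐ 18 (C7=O; C10–S; silyl groups).** The C7 aldehyde comes from the terminal vinyl group of 22 by anti-Markovnikov hydration and oxidation. A borane does this selectively in the presence of the trisubstituted C11=C12 bond, which an oxidative cleavage would not. The tertiary C4 hydroxyl is capped first (22), because a free γ-hydroxy aldehyde would close to a lactol. The sulfone 21 is made from the allylic alcohol 19 by substitution. It is installed only after C15 has been equilibrated, since the sulfone α-protons are more acidic than the lactone α-proton.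

**18 ⇐ 17 ⇐ 15 (C16=O, O–C3 bond; C15 configuration).** The lactone is formed by oxidative lactonisation of the 1,5-diol in 15 (primary C16 hydroxyl, secondary C3 hydroxyl). The C15 epimers of 17 are then equilibrated to the all-equatorial lactone 18, which sets the last stereocentre by thermodynamics.

**15 ⇐ 14 ⇐ 12 (C5–C6 bond; C16–O bond).** C6 and C7 arrive as a vinyl nucleophile that opens the 2,2-disubstituted epoxide of 14 at its CH2 terminus (C5), leaving C4 untouched. The C16 hydroxyl comes from hydroboration of the isopropenyl group of 12. This is done before the vinyl group is present, so the two borane-reactive alkenes never coexist and C16 needs no protecting group.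

**12 ⇐ 11 ⇐ 10 ⇐ 9 (epoxide at C4–C5; C3–H bond).** The erythro C3/C4 pair comes from a hydroxyl-directed epoxidation of the 2-substituted allylic alcohol 11. Its C3 configuration is set by catalyst-controlled reduction of the enone 10, which is the oxidation product of the epimeric alcohol 9.

**9 ⇐ 8 ⇐ 7 ⇐ 5 + 6 (C11=C12 bond).** C10 and C11 come from the phosphonate 6 by olefination of the methyl ketone of 5. Reduction gives the allylic alcohol 8, and its primary hydroxyl is silylated (9) so that it survives until the sulfone is needed.

**5 ⇐ 3 + 4 (C3–C4 bond); 3 ⇐ 1 (cleavage of the ring alkene).** Limonene (1) supplies C1 with the correct configuration together with C2, C3, C12–C17 and C20. Cleaving its ring alkene gives the keto aldehyde 3. An aldehyde-selective alkenyl addition of 4 then brings in C4, C5 and C18 and differentiates the two carbonyl groups without protection.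

## Alternatives that were turned down

**Alternative 1:** The disconnection is the lactone C3–O bond, cut on an already closed carbocycle. In the forward step the C16 carboxyl group of the macrocyclic bis-epoxy acid A2 opens the (3S,4S)-epoxide at C3 with inversion and gives A1, the 7-O-triethylsilyl ether of 37.

- **For:** one operation forms the lactone, sets C3 and releases the C4 hydroxyl. The six-membered mode at the secondary C3 should win over the seven-membered mode at the tertiary C4. The end game is short and nearly free of protecting groups. On lactone construction this plan is stronger than the chosen one, which needs a separate oxidation and an equilibration.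
- **Against:** A2 is itself a 14-membered ring, so a carbon–carbon macrocyclisation is still required and is only moved out of sight. Two E-trisubstituted olefins (C3=C4 and C11=C12) would have to be epoxidised with absolute control. The activation that opens one trisubstituted epoxide also threatens the other, which has a transannular hydroxyl nearby. C15 would have to be correct in a flexible macrocycle before lactonisation.
- **Comparison:** the chosen strategy sets C3/C4 on acyclic material by a directed epoxidation, and its ring closure carries no stereochemical demand.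

**Alternative 2:** The disconnection is at C1, cutting both C1–C14 and C1–C2. Lithiated 1,3-dithiane A5 is alkylated by the C14 iodide of the iodo epoxide A4. After a second lithiation it opens the C2–C3 epoxide at C2, closing the ring to the macrocyclic dithiane A3.

- **For:** two carbon–carbon bonds come from a cheap linchpin, the chain is assembled convergently, and the C3 configuration is carried in from the epoxide. On convergence it is stronger than the chosen, largely linear route.
- **Against:** the ring-closing event is the attack of a hindered 2-alkyl-2-lithio-dithiane on an epoxide. It needs a strong base in the presence of allylic protons and two silyl ethers, and it has to compete with intermolecular reaction. A3 still lacks C15–C17, so the lactone, C1 and C15 would have to be built on the macrocycle from a C1 ketone. That means two stereocentres set late under conformational control that cannot be predicted, plus a deoxygenation at C1.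
- **Comparison:** the chosen strategy offers a precursor in which all seven centres or their progenitors are fixed before the ring is closed.

**Alternative 3:** The disconnection is C6–C7, as an alkyne. A molybdenum alkylidyne such as Mo(≡CC6H4OMe)(OSiPh3)3 would metathesise the two methyl-capped alkynes of the diyne A7 to the 14-membered cycloalkyne A6, releasing 2-butyne A8.

- **For:** alkyne metathesis is among the most dependable ways to close a 14-membered ring. It ignores the olefins and the lactone, and the C1/C3/C4/C15 array is already in place. As a ring closure it is probably more reliable than the chosen step, and this point goes to the alternative.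
- **Against:** A6 has neither the C7 oxygen nor the C6 methylene. The conjugated enyne would have to be converted regioselectively into a C7 ketone and then reduced with control of the C7 configuration on the macrocycle. Both are open questions, and the C4 hydroxyl is too far away to guide them with confidence.
- **Comparison:** in the chosen strategy the ring closure leaves every oxygen function as it is and is followed only by a traceless desulfonylation, the epoxidation and a deprotection.

Key step: step 25

## Route

Atom numbers C1–C20 follow the cembrane skeleton defined in the analysis.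

Step 1
Reactants: 1 (R)-(+)-limonene
Product: 3 (3R)-6-oxo-3-(prop-1-en-2-yl)heptanal, via limonene ring ozonide 2 (not isolated)
Conditions: O3 (1.0 equiv, metered), CH2Cl2, −78 °C; then PPh3, −78 °C to rt
Reagents that add atoms: ozone, [O-][O+]=O
Why: Ozonolysis with reductive work-up; the electron-rich trisubstituted ring alkene reacts much faster than the 1,1-disubstituted isopropenyl group, so one equivalent should cleave only C3=C12, and the C1 stereocentre of 1 is not touched.

Step 2
Reactants: 3 (3R)-6-oxo-3-(prop-1-en-2-yl)heptanal; 4 2-bromopropene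
Product: 5 (5R)-7-hydroxy-8-methyl-5-(prop-1-en-2-yl)non-8-en-2-one (both epimers at the carbinol carbon, cembrane C3)
Conditions: CrCl2 (4 equiv), NiCl2 (2 mol%), DMF, rt
Reagents that add atoms: none
Why: Nozaki–Hiyama–Kishi coupling; the alkenylchromium species adds to aldehydes but not to ketones, which differentiates the two carbonyl groups without protection; the carbinol centre is formed unselectively and is reset in steps 6 and 7.

Step 3
Reactants: 5 hydroxy ketone; 6 triethyl phosphonoacetate
Product: 7 ethyl (2E,6R)-8-hydroxy-3,9-dimethyl-6-(prop-1-en-2-yl)deca-2,9-dienoate (both C8 epimers)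
Conditions: NaH, THF, 0 °C (anion of 6 preformed, 2 equiv); then 5, 0 °C to rt
Reagents that add atoms: none
Why: Horner–Wadsworth–Emmons olefination of the methyl ketone; the E ester should predominate and the minor Z ester is removed by chromatography; the stabilised phosphonate anion is too weak a base to deprotonate the free hydroxyl.

Step 4
Reactants: 7 hydroxy enoate
Product: 8 (2E,6R)-3,9-dimethyl-6-(prop-1-en-2-yl)deca-2,9-diene-1,8-diol (both C8 epimers)
Conditions: iBu2AlH (3.5 equiv), CH2Cl2, −78 °C; Rochelle salt work-up
Reagents that add atoms: none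
Why: 1,2-Reduction of the conjugated ester to the allylic alcohol with an aluminium hydride; alkenes and the existing hydroxyl are inert and the E geometry is retained.

Step 5
Reactants: 8 diol
Product: 9 (5R,8E)-10-[tert-butyl(dimethyl)silyl]oxy-2,8-dimethyl-5-(prop-1-en-2-yl)deca-1,8-dien-3-ol (both C3 epimers)
Conditions: TBSCl (1.05 equiv), imidazole, CH2Cl2, −20 to 0 °C
Reagents that add atoms: tert-butyldimethylsilyl chloride, CC(C)(C)[Si](C)(C)Cl
Why: Silylation is much faster at the unhindered primary allylic hydroxyl (C10) than at the secondary one flanked by the isopropenyl group, so the C10 oxygen is masked selectively.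

Step 6
Reactants: 9 silyl ether
Product: 10 (5R,8E)-10-[tert-butyl(dimethyl)silyl]oxy-2,8-dimethyl-5-(prop-1-en-2-yl)deca-1,8-dien-3-one
Conditions: Dess–Martin periodinane, NaHCO3, CH2Cl2, 0 °C to rt
Reagents that add atoms: none
Why: Dess–Martin oxidation of the secondary allylic alcohol to the α-substituted enone under buffered, non-epimerising conditions; both epimers of 9 converge on one ketone.

Step 7
Reactants: 10 enone
Product: 11 (3R,5R,8E)-10-[tert-butyl(dimethyl)silyl]oxy-2,8-dimethyl-5-(prop-1-en-2-yl)deca-1,8-dien-3-ol
Conditions: (S)-2-methyl-CBS-oxazaborolidine (20 mol%), catecholborane (1.5 equiv), toluene, −78 °C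
Reagents that add atoms: none
Why: Corey–Bakshi–Shibata reduction; the α-substituted alkenyl group acts as the large substituent, so the (S)-catalyst should deliver hydride to give the 3R carbinol (cembrane C3), and catecholborane at low temperature does not hydroborate the alkenes.

Step 8
Reactants: 11 (3R)-allylic alcohol
Product: 12 (1R,3R,6E)-8-[tert-butyl(dimethyl)silyl]oxy-6-methyl-1-[(2S)-2-methyloxiran-2-yl]-3-(prop-1-en-2-yl)oct-6-en-1-ol
Conditions: VO(acac)2 (5 mol%), t-BuOOH (1.5 equiv), CH2Cl2, 0 °C
Reagents that add atoms: tert-butyl hydroperoxide, CC(C)(C)OO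
Why: Vanadium-catalysed hydroxyl-directed epoxidation; only the allylic alkene is activated, and for a 2-substituted allylic alcohol the transition state that avoids 1,2-allylic strain gives the erythro epoxy alcohol, which sets C4 as S relative to the 3R carbinol.

Step 9
Reactants: 12 epoxy alcohol
Product: 14 (1R,3R,6E)-8-[tert-butyl(dimethyl)silyl]oxy-3-(1-hydroxypropan-2-yl)-6-methyl-1-[(2S)-2-methyloxiran-2-yl]oct-6-en-1-ol (both C15 epimers), via alkylborane 13 (not isolated)
Conditions: 9-BBN (1.5 equiv), THF, 0 °C to rt; then NaBO3·4H2O, THF/H2O, rt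
Reagents that add atoms: sodium perborate, [Na+].[Na+].O[B-]1(O)OO[B-](O)(O)OO1
Why: Anti-Markovnikov hydroboration–oxidation; 9-BBN adds to the 1,1-disubstituted isopropenyl group and not to the trisubstituted C11=C12 bond, and the mild perborate oxidation spares the epoxide; C15 is formed as both epimers and is corrected in step 12.

Step 10
Reactants: 14 epoxy diol
Product: 15 (4S,5R,7R,10E)-12-[tert-butyl(dimethyl)silyl]oxy-7-(1-hydroxypropan-2-yl)-4,10-dimethyldodeca-1,10-diene-4,5-diol (both C15 epimers)
Conditions: CH2=CHMgBr (5 equiv), CuI (15 mol%), THF, −40 to −20 °C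
Reagents that add atoms: vinylmagnesium bromide, C=C[Mg]Br
Why: Copper-catalysed Grignard opening of a 2,2-disubstituted epoxide at its CH2 terminus (C5), which forms C5–C6 and leaves the C4 configuration unchanged; the two hydroxyls are carried as magnesium alkoxides and the silyl ether is inert.

Step 11
Reactants: 15 triol
Product: 17 (4R,6R)-4-[(3E)-5-[tert-butyl(dimethyl)silyl]oxy-3-methylpent-3-en-1-yl]-6-[(2S)-2-hydroxypent-4-en-2-yl]-3-methyloxan-2-one (both C15 epimers), via lactol 16 (not isolated)
Conditions: TEMPO (20 mol%), PhI(OAc)2 (2.5 equiv), CH2Cl2, rt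
Reagents that add atoms: none
Why: Oxidative lactonisation of a 1,5-diol; the oxoammonium salt oxidises the primary C16 hydroxyl, the aldehyde closes to the six-membered lactol with the C3 hydroxyl and this is oxidised on to the δ-lactone; the tertiary hydroxyl and the alkenes do not react.

Step 12
Reactants: 17 lactone (C15 epimers)
Product: 18 (3S,4R,6R)-4-[(3E)-5-[tert-butyl(dimethyl)silyl]oxy-3-methylpent-3-en-1-yl]-6-[(2S)-2-hydroxypent-4-en-2-yl]-3-methyloxan-2-one
Conditions: KOtBu (0.3 equiv), t-BuOH/THF, 0 °C to rt
Reagents that add atoms: none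
Why: Base-mediated epimerisation through the lactone enolate; the 15S epimer has the methyl group and both ring substituents equatorial and should dominate at equilibrium, and C15 is the only enolisable centre; the minor epimer is recycled.

Step 13
Reactants: 18 (15S)-lactone
Product: 19 (3S,4R,6R)-4-[(3E)-5-hydroxy-3-methylpent-3-en-1-yl]-6-[(2S)-2-hydroxypent-4-en-2-yl]-3-methyloxan-2-one
Conditions: HF·pyridine, pyridine, THF, 0 °C to rt
Reagents that add atoms: none
Why: Fluoride cleavage of the primary allylic silyl ether under buffered, weakly acidic conditions that neither open the lactone nor epimerise C15.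

Step 14
Reactants: 19 allylic alcohol
Product: 21 (3S,4R,6R)-6-[(2S)-2-hydroxypent-4-en-2-yl]-3-methyl-4-[(3E)-3-methyl-5-(phenylsulfonyl)pent-3-en-1-yl]oxan-2-one, via allylic chloride 20 (not isolated)
Conditions: MsCl, LiCl, 2,4,6-collidine, DMF, 0 °C; then PhSO2Na, Bu4NI (cat.), rt
Reagents that add atoms: sodium benzenesulfinate, [Na+].[O-]S(=O)c1ccccc1
Why: The primary allylic alcohol is converted through its mesylate into the chloride and displaced by sulfinate at sulfur in a direct substitution at the primary carbon, which retains the E olefin; the tertiary hydroxyl does not react.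

Step 15
Reactants: 21 allylic sulfone
Product: 22 C4 triethylsilyl ether of 21
Conditions: Et3SiOTf (1.5 equiv), 2,6-lutidine, CH2Cl2, −78 to −20 °C
Reagents that add atoms: triethylsilyl trifluoromethanesulfonate, CC[Si](CC)(CC)OS(=O)(=O)C(F)(F)F
Why: Silyl triflate silylation of the hindered tertiary alcohol; capping O4 prevents the C7 aldehyde made in step 17 from closing to a five-membered lactol.

Step 16
Reactants: 22 silyl ether
Product: 24 primary C7 alcohol (6-[(2S)-5-hydroxy-2-(triethylsilyloxy)pentan-2-yl] analogue of 22), via alkylborane 23 (not isolated)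
Conditions: 9-BBN (1.5 equiv), THF, 0 °C to rt; then NaBO3·4H2O, THF/H2O, rt
Reagents that add atoms: sodium perborate, [Na+].[Na+].O[B-]1(O)OO[B-](O)(O)OO1
Why: Anti-Markovnikov hydroboration–oxidation of the monosubstituted vinyl group; 9-BBN leaves the trisubstituted C11=C12 bond, the lactone and the sulfone alone, so C7 is oxygenated without an oxidative cleavage that could not tell the alkenes apart.

Step 17
Reactants: 24 primary alcohol
Product: 25 (4S)-4-[(2R,4R,5S)-5-methyl-4-[(3E)-3-methyl-5-(phenylsulfonyl)pent-3-en-1-yl]-6-oxooxan-2-yl]-4-(triethylsilyloxy)pentanal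
Conditions: Dess–Martin periodinane, NaHCO3, CH2Cl2, 0 °C to rt
Reagents that add atoms: none
Why: Dess–Martin oxidation of the primary alcohol to the C7 aldehyde; with O4 silylated the aldehyde stays open-chain.

Step 18
Reactants: 26 2-bromoprop-2-en-1-ol
Product: 27 (2-bromoprop-2-en-1-yl)oxy(triethyl)silane
Conditions: Et3SiCl, imidazole, CH2Cl2, 0 °C
Reagents that add atoms: triethylsilyl chloride, CC[Si](CC)(CC)Cl
Why: Standard silylation of the primary alcohol; the triethylsilyl ether survives the chromium coupling, oxidation and reduction and is later removed in the presence of the C7 tert-butyldimethylsilyl ether.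

Step 19
Reactants: 25 aldehyde; 27 alkenyl bromide
Product: 28 C7 allylic alcohol (both C7 epimers) carrying C8(=C19H2)–C9H2–OSiEt3
Conditions: CrCl2 (5 equiv), NiCl2 (2 mol%), DMF/THF, rt
Reagents that add atoms: none
Why: Nozaki–Hiyama–Kishi coupling forms C7–C8; the alkenylchromium reagent does not attack the lactone and is not basic enough to deprotonate the sulfone; C7 is formed unselectively and is reset in steps 20 and 21.

Step 20
Reactants: 28 allylic alcohol
Product: 29 C7 enone
Conditions: Dess–Martin periodinane, NaHCO3, CH2Cl2, 0 °C to rt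
Reagents that add atoms: none
Why: Dess–Martin oxidation of the secondary allylic alcohol converges both C7 epimers on the α-methylene ketone.

Step 21
Reactants: 29 enone
Product: 30 (7S)-allylic alcohol
Conditions: (R)-2-methyl-CBS-oxazaborolidine (20 mol%), catecholborane (1.5 equiv), toluene, −78 °C
Reagents that add atoms: none
Why: Corey–Bakshi–Shibata reduction with the α-substituted alkenyl group as the large substituent; the (R)-catalyst should give the 7S carbinol, independent of the distant stereocentres, and the lactone is not reduced.

Step 22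
Reactants: 30 (7S)-alcohol
Product: 31 C7 tert-butyldimethylsilyl ether
Conditions: TBSOTf, 2,6-lutidine, CH2Cl2, −78 °C
Reagents that add atoms: tert-butyldimethylsilyl trifluoromethanesulfonate, CC(C)(C)[Si](C)(C)OS(=O)(=O)C(F)(F)F
Why: Silyl triflate protection of the secondary allylic alcohol, so that O7 cannot attack the carbonate or the π-allyl complex in step 25.

Step 23
Reactants: 31 tris-silyl ether
Product: 32 diol with free primary C9 and tertiary C4 hydroxyls
Conditions: PPTS (30 mol%), MeOH/CH2Cl2, rt
Reagents that add atoms: none
Why: Acid-catalysed methanolysis cleaves triethylsilyl ethers far faster than a secondary tert-butyldimethylsilyl ether, so both triethylsilyl groups are removed and O7 stays protected.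

Step 24
Reactants: 32 diol
Product: 33 C9 methyl carbonate (seco allylic sulfone–allylic carbonate)
Conditions: ClCO2Me (1.5 equiv), pyridine, CH2Cl2, 0 °C
Reagents that add atoms: methyl chloroformate, COC(=O)Cl
Why: Acylation of the primary allylic alcohol; the tertiary C4 hydroxyl does not react under these conditions.

Step 25
Reactants: 33 seco allylic sulfone–allylic carbonate
Product: 34 macrocyclic C10 sulfone (both C10 epimers)
Conditions: Pd(PPh3)4 (10 mol%), THF, 65 °C, 33 added over 12 h by syringe pump to a final 1 mM
Reagents that add atoms: none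
Why: Zerovalent palladium ionises the C9 methyl carbonate with loss of CO2 to a 2-substituted π-allyl complex of divalent palladium and methoxide, and the methoxide deprotonates C10 of the allylic sulfone, the most acidic C–H in 33, so base and electrophile arise together and only in catalytic concentration. The sulfonyl carbanion attacks a CH2 terminus of the π-allyl unit on the face opposite to palladium, forming C9–C10 and regenerating zerovalent palladium. The closest known reaction type is the intramolecular Tsuji–Trost allylic alkylation of sulfone-stabilised carbanions used for macrocarbocycles, run here under base-free carbonate conditions. The 14-membered ring closes in the exo sense at a primary carbon, with palladium and C19 outside the ring, and slow addition to a dilute catalyst solution favours ring closure over oligomerisation. The only new stereocentre is C10; it is not controlled, both epimers are expected, and it is erased in step 26. The step needs attack through the α-carbon of the sulfonyl allyl anion with retention of the E C11=C12 geometry, which the charge-localising sulfonyl group secures, and it needs no regiocontrol at the electrophile because the C9 and C19 termini are equivalent. The lactone, the free C4 hydroxyl and the C7 silyl ether are spectators under these neutral conditions, and the C15 configuration is the thermodynamic one and is not at risk from traces of alkoxide.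

Step 26
Reactants: 34 macrocyclic sulfone
Product: 35 macrocyclic E-olefin (C10 methylene; 7-O-tert-butyldimethylsilyl, lactone and C4 hydroxyl as in 34)
Conditions: SmI2 (6 equiv), HMPA, THF, MeOH, −20 °C
Reagents that add atoms: none
Why: Reductive desulfonylation by single-electron transfer from divalent samarium; the C–S bond of the allylic sulfone is cleaved and the allyl intermediate is protonated by methanol, which should give mainly the more substituted C11=C12 olefin; the lactone and the silyl ether are not reduced at this temperature.

Step 27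
Reactants: 35 macrocyclic olefin
Product: 36 (11S,12S)-epoxide, the 7-O-tert-butyldimethylsilyl ether of the target
Conditions: ent-Shi ketone (L-fructose-derived enantiomer of 1,2:4,5-di-O-isopropylidene-D-erythro-2,3-hexodiulo-2,6-pyranose, 30 mol%), Oxone (2KHSO5·KHSO4·K2SO4), K2CO3, Bu4NHSO4, MeCN/CH2(OMe)2, aqueous Na2B4O7 buffer, 0 °C
Reagents that add atoms: potassium peroxymonosulfate, [K+].[O-]S(=O)(=O)OO
Why: Shi asymmetric epoxidation; the chiral dioxirane reacts with the electron-rich E-trisubstituted C11=C12 bond in preference to the 1,1-disubstituted C8=C19 bond, and the antipode of the usual D-fructose-derived ketone (which gives R,R-epoxides from such olefins) should deliver oxygen to the face that gives 11S,12S.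

Step 28
Reactants: 36 silyl ether
Product: 37 target compound
Conditions: Bu4NF, AcOH, THF, 0 °C to rt
Reagents that add atoms: none
Why: Fluoride cleavage of the secondary silyl ether; buffering with acetic acid keeps the medium close to neutral so that the epoxide and the lactone survive.

## Compound list

1 | (R)-(+)-limonene, (4R)-1-methyl-4-(prop-1-en-2-yl)cyclohex-1-ene | CC1=CC[C@@H](CC1)C(C)=C | starting material
2 | ring ozonide of 1, (4R)-1-methyl-4-(prop-1-en-2-yl)-7,8,9-trioxabicyclo[4.2.1]nonane | CC12CC[C@@H](C(C)=C)CC(OO1)O2 | intermediate (not isolated)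
3 | (3R)-6-oxo-3-(prop-1-en-2-yl)heptanal | CC(=O)CC[C@@H](C(C)=C)CC=O | intermediate
4 | 2-bromopropene | CC(Br)=C | starting material
5 | (5R)-7-hydroxy-8-methyl-5-(prop-1-en-2-yl)non-8-en-2-one, both C7 epimers | CC(=O)CC[C@@H](C(C)=C)CC(O)C(C)=C | intermediate
6 | triethyl phosphonoacetate | CCOC(=O)CP(=O)(OCC)OCC | starting material
7 | ethyl (2E,6R)-8-hydroxy-3,9-dimethyl-6-(prop-1-en-2-yl)deca-2,9-dienoate, both C8 epimers | CCOC(=O)/C=C(\C)CC[C@@H](C(C)=C)CC(O)C(C)=C | intermediate
8 | (2E,6R)-3,9-dimethyl-6-(prop-1-en-2-yl)deca-2,9-diene-1,8-diol, both C8 epimers | OC/C=C(\C)CC[C@@H](C(C)=C)CC(O)C(C)=C | intermediate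
9 | (5R,8E)-10-[tert-butyl(dimethyl)silyl]oxy-2,8-dimethyl-5-(prop-1-en-2-yl)deca-1,8-dien-3-ol, both C3 epimers | CC(C)(C)[Si](C)(C)OC/C=C(\C)CC[C@@H](C(C)=C)CC(O)C(C)=C | intermediate
10 | (5R,8E)-10-[tert-butyl(dimethyl)silyl]oxy-2,8-dimethyl-5-(prop-1-en-2-yl)deca-1,8-dien-3-one | CC(C)(C)[Si](C)(C)OC/C=C(\C)CC[C@@H](C(C)=C)CC(=O)C(C)=C | intermediate
11 | (3R,5R,8E)-10-[tert-butyl(dimethyl)silyl]oxy-2,8-dimethyl-5-(prop-1-en-2-yl)deca-1,8-dien-3-ol | CC(C)(C)[Si](C)(C)OC/C=C(\C)CC[C@@H](C(C)=C)C[C@@H](O)C(C)=C | intermediate
12 | (1R,3R,6E)-8-[tert-butyl(dimethyl)silyl]oxy-6-methyl-1-[(2S)-2-methyloxiran-2-yl]-3-(prop-1-en-2-yl)oct-6-en-1-ol | CC(C)(C)[Si](C)(C)OC/C=C(\C)CC[C@@H](C(C)=C)C[C@@H](O)[C@]1(C)CO1 | intermediate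
13 | B-alkyl-9-borabicyclo[3.3.1]nonane adduct of 12 (boron on C16, both C15 epimers) | CC(C)(C)[Si](C)(C)OC/C=C(\C)CC[C@@H](C(C)CB1C2CCCC1CCC2)C[C@@H](O)[C@]1(C)CO1 | intermediate (not isolated)
14 | (1R,3R,6E)-8-[tert-butyl(dimethyl)silyl]oxy-3-(1-hydroxypropan-2-yl)-6-methyl-1-[(2S)-2-methyloxiran-2-yl]oct-6-en-1-ol, both C15 epimers | CC(C)(C)[Si](C)(C)OC/C=C(\C)CC[C@@H](C(C)CO)C[C@@H](O)[C@]1(C)CO1 | intermediate
15 | (4S,5R,7R,10E)-12-[tert-butyl(dimethyl)silyl]oxy-7-(1-hydroxypropan-2-yl)-4,10-dimethyldodeca-1,10-diene-4,5-diol, both C15 epimers | CC(C)(C)[Si](C)(C)OC/C=C(\C)CC[C@@H](C(C)CO)C[C@@H](O)[C@@](C)(O)CC=C | intermediate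
16 | (4R,6R)-4-[(3E)-5-[tert-butyl(dimethyl)silyl]oxy-3-methylpent-3-en-1-yl]-6-[(2S)-2-hydroxypent-4-en-2-yl]-3-methyloxan-2-ol (lactol, C15 epimers) | CC(C)(C)[Si](C)(C)OC/C=C(\C)CC[C@@H]1C[C@@H](OC(O)C1C)[C@@](C)(O)CC=C | intermediate (not isolated)
17 | (4R,6R)-4-[(3E)-5-[tert-butyl(dimethyl)silyl]oxy-3-methylpent-3-en-1-yl]-6-[(2S)-2-hydroxypent-4-en-2-yl]-3-methyloxan-2-one, both C15 epimers | CC(C)(C)[Si](C)(C)OC/C=C(\C)CC[C@@H]1C[C@@H](OC(=O)C1C)[C@@](C)(O)CC=C | intermediate
18 | (3S,4R,6R)-4-[(3E)-5-[tert-butyl(dimethyl)silyl]oxy-3-methylpent-3-en-1-yl]-6-[(2S)-2-hydroxypent-4-en-2-yl]-3-methyloxan-2-one | CC(C)(C)[Si](C)(C)OC/C=C(\C)CC[C@@H]1C[C@@H](OC(=O)[C@H]1C)[C@@](C)(O)CC=C | intermediate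
19 | (3S,4R,6R)-4-[(3E)-5-hydroxy-3-methylpent-3-en-1-yl]-6-[(2S)-2-hydroxypent-4-en-2-yl]-3-methyloxan-2-one | OC/C=C(\C)CC[C@@H]1C[C@@H](OC(=O)[C@H]1C)[C@@](C)(O)CC=C | intermediate
20 | (3S,4R,6R)-4-[(3E)-5-chloro-3-methylpent-3-en-1-yl]-6-[(2S)-2-hydroxypent-4-en-2-yl]-3-methyloxan-2-one | ClC/C=C(\C)CC[C@@H]1C[C@@H](OC(=O)[C@H]1C)[C@@](C)(O)CC=C | intermediate (not isolated)
21 | (3S,4R,6R)-6-[(2S)-2-hydroxypent-4-en-2-yl]-3-methyl-4-[(3E)-3-methyl-5-(phenylsulfonyl)pent-3-en-1-yl]oxan-2-one | O=S(=O)(c1ccccc1)C/C=C(\C)CC[C@@H]1C[C@@H](OC(=O)[C@H]1C)[C@@](C)(O)CC=C | intermediate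
22 | (3S,4R,6R)-3-methyl-4-[(3E)-3-methyl-5-(phenylsulfonyl)pent-3-en-1-yl]-6-[(2S)-2-(triethylsilyloxy)pent-4-en-2-yl]oxan-2-one | O=S(=O)(c1ccccc1)C/C=C(\C)CC[C@@H]1C[C@@H](OC(=O)[C@H]1C)[C@@](C)(O[Si](CC)(CC)CC)CC=C | intermediate
23 | B-alkyl-9-borabicyclo[3.3.1]nonane adduct of 22 (boron on C7) | O=S(=O)(c1ccccc1)C/C=C(\C)CC[C@@H]1C[C@@H](OC(=O)[C@H]1C)[C@@](C)(O[Si](CC)(CC)CC)CCCB1C2CCCC1CCC2 | intermediate (not isolated)
24 | (3S,4R,6R)-6-[(2S)-5-hydroxy-2-(triethylsilyloxy)pentan-2-yl]-3-methyl-4-[(3E)-3-methyl-5-(phenylsulfonyl)pent-3-en-1-yl]oxan-2-one | O=S(=O)(c1ccccc1)C/C=C(\C)CC[C@@H]1C[C@@H](OC(=O)[C@H]1C)[C@@](C)(O[Si](CC)(CC)CC)CCCO | intermediate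
25 | (4S)-4-[(2R,4R,5S)-5-methyl-4-[(3E)-3-methyl-5-(phenylsulfonyl)pent-3-en-1-yl]-6-oxooxan-2-yl]-4-(triethylsilyloxy)pentanal | O=S(=O)(c1ccccc1)C/C=C(\C)CC[C@@H]1C[C@@H](OC(=O)[C@H]1C)[C@@](C)(O[Si](CC)(CC)CC)CCC=O | intermediate
26 | 2-bromoprop-2-en-1-ol (2-bromoallyl alcohol) | OCC(Br)=C | starting material
27 | (2-bromoprop-2-en-1-yl)oxy(triethyl)silane | CC[Si](CC)(CC)OCC(Br)=C | intermediate
28 | seco chain with C7 hydroxyl (both C7 epimers), C8 methylene, C9 triethylsilyl ether, C4 triethylsilyl ether, lactone and C10 sulfone | O=S(=O)(c1ccccc1)C/C=C(\C)CC[C@@H]1C[C@@H](OC(=O)[C@H]1C)[C@@](C)(O[Si](CC)(CC)CC)CCC(O)C(=C)CO[Si](CC)(CC)CC | intermediate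
29 | C7 ketone (α-methylene enone) corresponding to 28 | O=S(=O)(c1ccccc1)C/C=C(\C)CC[C@@H]1C[C@@H](OC(=O)[C@H]1C)[C@@](C)(O[Si](CC)(CC)CC)CCC(=O)C(=C)CO[Si](CC)(CC)CC | intermediate
30 | (7S)-alcohol corresponding to 28 | O=S(=O)(c1ccccc1)C/C=C(\C)CC[C@@H]1C[C@@H](OC(=O)[C@H]1C)[C@@](C)(O[Si](CC)(CC)CC)CC[C@H](O)C(=C)CO[Si](CC)(CC)CC | intermediate
31 | 7-O-tert-butyldimethylsilyl ether of 30 (O4 and O9 as triethylsilyl ethers) | O=S(=O)(c1ccccc1)C/C=C(\C)CC[C@@H]1C[C@@H](OC(=O)[C@H]1C)[C@@](C)(O[Si](CC)(CC)CC)CC[C@H](O[Si](C)(C)C(C)(C)C)C(=C)CO[Si](CC)(CC)CC | intermediate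
32 | diol with free C9 and C4 hydroxyls, 7-O-tert-butyldimethylsilyl ether | O=S(=O)(c1ccccc1)C/C=C(\C)CC[C@@H]1C[C@@H](OC(=O)[C@H]1C)[C@@](C)(O)CC[C@H](O[Si](C)(C)C(C)(C)C)C(=C)CO | intermediate
33 | seco allylic sulfone–allylic methyl carbonate (cyclisation precursor) | O=S(=O)(c1ccccc1)C/C=C(\C)CC[C@@H]1C[C@@H](OC(=O)[C@H]1C)[C@@](C)(O)CC[C@H](O[Si](C)(C)C(C)(C)C)C(=C)COC(=O)OC | intermediate
34 | macrocyclic C10 phenyl sulfone, both C10 epimers | C=C1CC(S(=O)(=O)c2ccccc2)/C=C(\C)CC[C@@H]2C[C@@H](OC(=O)[C@H]2C)[C@@](C)(O)CC[C@@H]1O[Si](C)(C)C(C)(C)C | intermediate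
35 | macrocyclic (11E)-olefin, 7-O-tert-butyldimethylsilyl ether | C=C1CC/C=C(\C)CC[C@@H]2C[C@@H](OC(=O)[C@H]2C)[C@@](C)(O)CC[C@@H]1O[Si](C)(C)C(C)(C)C | intermediate
36 | (11S,12S)-epoxide, 7-O-tert-butyldimethylsilyl ether of the target | C=C1CC[C@@H]2O[C@@]2(C)CC[C@@H]2C[C@@H](OC(=O)[C@H]2C)[C@@](C)(O)CC[C@@H]1O[Si](C)(C)C(C)(C)C | intermediate
37 | CNP0262409.2, (1R,3R,4S,7S,11S,12S,15S)-configured epoxy cembranolide | C=C1CC[C@@H]2O[C@@]2(C)CC[C@@H]2C[C@@H](OC(=O)[C@H]2C)[C@@](C)(O)CC[C@@H]1O | target

## Step count and least certain steps

Total: 28 steps. The longest linear sequence is 27 steps (steps 1–17 and 19–28, from 1 to 37); step 18 is a one-step side branch.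

**Step 25 (key step).** The most likely failure is that ring closure loses to intermolecular alkylation, or that the π-allyl complex is captured by methoxide before the sulfone is deprotonated, giving oligomers or an allyl methyl ether. Attack through the γ-carbon of the sulfonyl allyl anion is a lesser concern. The fallback forms the same C9–C10 bond without palladium:
- It sets out from 31. Brief acid methanolysis at 0 °C removes only the primary triethylsilyl group and gives the C9 alcohol F1.
- CBr4/PPh3 converts this into the allylic bromide F2.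
- Slow addition of F2 to KN(SiMe3)2 (1.1 equiv) in THF at −78 to 0 °C under high dilution generates the sulfonyl carbanion, which displaces the bromide in a direct intramolecular alkylation to give the macrocyclic sulfone with a C4 triethylsilyl ether F3.
- PPTS in methanol removes the remaining triethylsilyl group, and the fallback rejoins the route at 34.

**Step 26.** The allyl intermediate may be protonated at the more substituted terminus, which would move the double bond out of the C11=C12 position and could erode the E geometry. The fallback replaces electron transfer by hydride delivery through a π-allyl complex. From 34, PdCl2(dppp) and LiBHEt3 in THF at 0 °C place hydride on the less hindered C10 terminus with retention of the E olefin. The lactone is reduced at the same time, giving the desulfonylated triol F4. Oxidative lactonisation of F4 with TEMPO and PhI(OAc)2, as in step 11, rejoins the route at 35.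

**Step 27.** Face selectivity may be poor if the macrocycle's preferred conformation opposes the catalyst. The C8=C19 bond may compete, and the lactone may be slowly hydrolysed in the basic buffer. The fallback gives up reagent control: from 35, buffered mCPBA (NaHCO3, CH2Cl2, −20 °C) epoxidises the more nucleophilic trisubstituted olefin from the peripheral face of the ring. The (11R,12R)-epoxide F5 formed alongside is removed by chromatography, and the fallback rejoins the route at 36.

**Step 12.** Equilibration may stop at an unfavourable ratio, or the alkoxide may open the lactone. The fallback moves the epimerisation to the aldehyde oxidation level, where the α-proton is far more acidic. From 15, Dess–Martin periodinane (1.1 equiv) gives the lactol 16, which is isolated. DBU in CH2Cl2 equilibrates C15 through the open hydroxy aldehyde to the all-equatorial (15S)-lactol F6. Oxidation with TEMPO and PhI(OAc)2 then rejoins the route at 18.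

**Step 1.** Site selectivity may be lost through partial ozonolysis of the isopropenyl group. The fallback separates the two events. From 1, mCPBA epoxidises only the trisubstituted ring alkene to limonene 1,2-oxide F7. H5IO6 in THF/H2O cleaves the epoxide through the diol, and the fallback rejoins the route at 3.

## Further compounds

F1 | step 25 | C9 alcohol with C4 triethylsilyl and C7 tert-butyldimethylsilyl ethers | O=S(=O)(c1ccccc1)C/C=C(\C)CC[C@@H]1C[C@@H](OC(=O)[C@H]1C)[C@@](C)(O[Si](CC)(CC)CC)CC[C@H](O[Si](C)(C)C(C)(C)C)C(=C)CO
F2 | step 25 | C9 allylic bromide corresponding to F1 | O=S(=O)(c1ccccc1)C/C=C(\C)CC[C@@H]1C[C@@H](OC(=O)[C@H]1C)[C@@](C)(O[Si](CC)(CC)CC)CC[C@H](O[Si](C)(C)C(C)(C)C)C(=C)CBr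
F3 | step 25 | macrocyclic C10 sulfone with C4 triethylsilyl ether | C=C1CC(S(=O)(=O)c2ccccc2)/C=C(\C)CC[C@@H]2C[C@@H](OC(=O)[C@H]2C)[C@@](C)(O[Si](CC)(CC)CC)CC[C@@H]1O[Si](C)(C)C(C)(C)C
F4 | step 26 | desulfonylated macrocyclic triol (C16, C3 and C4 hydroxyls free, 7-O-tert-butyldimethylsilyl) | C=C1CC/C=C(\C)CC[C@@H]([C@H](C)CO)C[C@@H](O)[C@@](C)(O)CC[C@@H]1O[Si](C)(C)C(C)(C)C
F5 | step 27 | (11R,12R)-epoxide diastereomer of 36 | C=C1CC[C@H]2O[C@]2(C)CC[C@@H]2C[C@@H](OC(=O)[C@H]2C)[C@@](C)(O)CC[C@@H]1O[Si](C)(C)C(C)(C)C
F6 | step 12 | (15S)-lactol, all-equatorial epimer of 16 | CC(C)(C)[Si](C)(C)OC/C=C(\C)CC[C@@H]1C[C@@H](OC(O)[C@H]1C)[C@@](C)(O)CC=C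
F7 | step 1 | (4R)-limonene 1,2-oxide | CC12CC[C@@H](C(C)=C)CC1O2
A1 | alternative 1 | 7-O-triethylsilyl ether of 37 | C=C1CC[C@@H]2O[C@@]2(C)CC[C@@H]2C[C@@H](OC(=O)[C@H]2C)[C@@](C)(O)CC[C@@H]1O[Si](CC)(CC)CC
A2 | alternative 1 | macrocyclic (3S,4S;11S,12S)-bis-epoxy acid, 7-O-triethylsilyl ether | C=C1CC[C@@H]2O[C@@]2(C)CC[C@@H]([C@H](C)C(=O)O)C[C@@H]2O[C@@]2(C)CC[C@@H]1O[Si](CC)(CC)CC
A3 | alternative 2 | macrocyclic C1 dithiane with free C3 hydroxyl | C=C1CC/C=C(\C)CCC2(SCCCS2)C[C@@H](O)[C@@](C)(O[Si](CC)(CC)CC)CC[C@@H]1O[Si](C)(C)C(C)(C)C
A4 | alternative 2 | acyclic C14 iodide with C2–C3 epoxide | ICC/C(C)=C/CCC(=C)[C@@H](O[Si](C)(C)C(C)(C)C)CC[C@](C)(O[Si](CC)(CC)CC)[C@H]1CO1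
A5 | alternative 2 | 1,3-dithiane | C1CSCSC1
A6 | alternative 3 | 14-membered C6≡C7 cycloalkyne | C=C1CC/C=C(\C)CC[C@@H]2C[C@@H](OC(=O)[C@H]2C)[C@@](C)(O[Si](CC)(CC)CC)CC#C1
A7 | alternative 3 | acyclic diyne with two methyl-capped alkynes | CC#CC(=C)CC/C=C(\C)CC[C@@H]1C[C@@H](OC(=O)[C@H]1C)[C@@](C)(O[Si](CC)(CC)CC)CC#CC
A8 | alternative 3 | 2-butyne | CC#CC
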